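**Retrosynthetic overview**

1. The aryl ether O–Cβ bond is cut last: a Mitsunobu inversion joins the bicyclic phenol 15 to the threo, silylene-protected arylglycerol 27 (from an Evans syn-glycolate aldol) and gives the erythro (αR,βS) ether.
2. The strategy rests on one feature of the 3,7-dioxabicyclo[3.3.0]octan-2-one: the aryl group on C6 (bonded to O7) and the C4 oxymethylene arm on C5 are cis on the oxolane ring (C5, C6, O7, C8, C1). This is the pattern of a cis-β,γ-disubstituted α-methylene-γ-butyrolactone with C8 as the exocyclic methylene and C2 as the carbonyl.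
3. That temporary lactone (ring T: C1, C2, O7, C6, C5) is cut at C5–C6 and O7–C2 into aldehyde 8 and the (E)-2-(methoxycarbonyl)allylboronate 6 (allylboration–lactonisation under a chiral phosphoric acid).
4. Ring order: ring T first (step 5); then acyl transfer from O7 to O3 makes lactone ring A (C1, C2, O3, C4, C5) and the freed O7 closes oxolane ring B onto C8 (step 7).

Key step: step 5

Remark 1: core atoms are numbered as in 3,7-dioxabicyclo[3.3.0]octan-2-one (C1, C2 carbonyl, O3, C4, C5, C6 aryl-bearing, O7, C8); the side-chain carbons are Cα (benzylic carbinol), Cβ (aryloxy-bearing) and Cγ (CH2OH).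
Remark 2: the (R)-phosphoric acid is assumed to direct the allyl group to the Re face of 8, as it does with simple allyl and crotyl pinacol boronates; if the sense is opposite with boronate 6, the (S)-acid is used.

**Route**

Step 1
Reactants: 1 (tert-butyldimethylsilyloxy)acetaldehyde; 2 methyl acrylate
Product: 3 methyl 4-[(tert-butyldimethylsilyl)oxy]-3-hydroxy-2-methylidenebutanoate (racemic)
Conditions: 1,4-diazabicyclo[2.2.2]octane (0.5 equiv), methyl acrylate (3 equiv, neat), rt
Reagents that add atoms: none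
Why: Morita–Baylis–Hillman reaction of an activated α-silyloxy aldehyde; the new carbinol centre is racemic and is erased in step 3.

Step 2
Reactants: 3 methyl 4-[(tert-butyldimethylsilyl)oxy]-3-hydroxy-2-methylidenebutanoate
Product: 4 methyl 3-acetoxy-4-[(tert-butyldimethylsilyl)oxy]-2-methylidenebutanoate (racemic)
Conditions: AcCl, pyridine, CH2Cl2, 0 °C
Reagents that add atoms: acetyl chloride, CC(=O)Cl
Why: O-acetylation of the secondary allylic alcohol, run cold and briefly so that the acetate does not undergo allylic transposition.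

Step 3
Reactants: 4 methyl 3-acetoxy-4-[(tert-butyldimethylsilyl)oxy]-2-methylidenebutanoate; 5 bis(pinacolato)diboron
Product: 6 methyl (E)-4-[(tert-butyldimethylsilyl)oxy]-2-[(4,4,5,5-tetramethyl-1,3,2-dioxaborolan-2-yl)methyl]but-2-enoate
Conditions: CuCl (10 mol%), LiCl (10 mol%), KOAc, DMF, rt
Reagents that add atoms: none
Why: Copper-catalysed SN2' borylation of a Morita–Baylis–Hillman acetate (borylcupration of the acrylate, then loss of acetate), which should place CH2OTBS trans to the ester and cis to the CH2B carbon, the usual outcome for ester substrates.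

Step 4
Reactants: 7 syringaldehyde
Product: 8 4-(benzyloxy)-3,5-dimethoxybenzaldehyde
Conditions: BnBr, K2CO3, DMF, 60 °C
Reagents that add atoms: benzyl bromide, BrCc1ccccc1
Why: Williamson etherification of the acidic phenol.

Step 5
Reactants: 8 4-(benzyloxy)-3,5-dimethoxybenzaldehyde; 6 methyl (E)-4-[(tert-butyldimethylsilyl)oxy]-2-[(pinacolboryl)methyl]but-2-enoate
Product: 10 (4R,5R)-5-[4-(benzyloxy)-3,5-dimethoxyphenyl]-4-{[(tert-butyldimethylsilyl)oxy]methyl}-3-methylideneoxolan-2-one (cis), via borate 9 (not isolated)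
Conditions: (R)-3,3'-bis(2,4,6-triisopropylphenyl)-1,1'-binaphthyl-2,2'-diyl hydrogen phosphate (10 mol%), 4 Å molecular sieves, toluene, rt to 40 °C; then 50 °C
Reagents that add atoms: none
Why: The phosphoric acid hydrogen-bonds to a boronate oxygen, aldehyde 8 binds to boron, and the allyl unit is transferred through a closed six-membered chair transition state, forming C5–C6 and borate 9; the O7–B oxygen of 9 then attacks the methyl ester and closes ring T by 5-exo-trig acyl substitution with loss of the methoxyborane. The closest known reactions are the thermal or acid-promoted allylboration–lactonisation of aldehydes with 2-(alkoxycarbonyl)allylboronates to α-methylene-γ-butyrolactones and the allyl- and crotylboration of aryl aldehydes with pinacol boronates catalysed by this phosphoric acid. C5 is set by the boronate geometry: CH2OTBS is cis to the CH2B carbon and must sit axial in the chair while the aryl group sits equatorial, which gives the syn borate and hence the cis lactone. C6 is set by the catalyst, which should direct the allyl group to the Re face of the aldehyde and give 6R. The step needs syn selectivity, Re-face selectivity and no ionisation at C6; the first comes from the stereodefined (E)-boronate, the second from the acid, and the third from using only a weak acid at or below 50 °C, because strong acids epimerise such aryl lactones to the trans isomers through the benzylic cation.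

Step 6
Reactants: 10 (4R,5R)-5-[4-(benzyloxy)-3,5-dimethoxyphenyl]-4-{[(tert-butyldimethylsilyl)oxy]methyl}-3-methylideneoxolan-2-one
Product: 11 (4R,5R)-5-[4-(benzyloxy)-3,5-dimethoxyphenyl]-4-(hydroxymethyl)-3-methylideneoxolan-2-one
Conditions: Bu4NF, AcOH (1:1), THF, 0 °C to rt
Reagents that add atoms: none
Why: Fluoride cleaves the primary silyl ether, and the acetic acid buffer keeps the freed alkoxide from starting uncontrolled acyl transfer or conjugate addition.

Step 7
Reactants: 11 (4R,5R)-5-[4-(benzyloxy)-3,5-dimethoxyphenyl]-4-(hydroxymethyl)-3-methylideneoxolan-2-one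
Product: 14 (1R,5R,6R)-6-[4-(benzyloxy)-3,5-dimethoxyphenyl]-3,7-dioxabicyclo[3.3.0]octan-2-one, via translactonised lactone 12 (not isolated), via iodomethyl lactone 13 (not isolated)
Conditions: Cs2CO3 (0.3 equiv), Bu4NI (0.2 equiv), MeCN (0.02 M), rt to 40 °C
Reagents that add atoms: none
Why: Proposed new method: base-mediated acyl transfer from O7 to the C4 hydroxyl (5-exo-trig translactonisation, known for β-hydroxymethyl γ-lactones) should give 12 and free the benzylic O7–H, whose addition to C8 is a formally 5-endo-trig oxa-Michael closure that is slow for oxygen nucleophiles; iodide is meant to add reversibly to the methylene lactone to give the α-iodomethyl lactone 13, which the O7 alkoxide closes by 5-exo-tet SN2 to ring B, while C1 is protonated and equilibrated by the base to the cis ring fusion, the only unstrained one; the closest known reaction types are base-mediated intramolecular oxa-Michael additions to α-methylene lactones and iodide-relayed conjugate addition–substitution sequences such as iodide-mediated halo-aldol reactions.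

Step 8
Reactants: 14 (1R,5R,6R)-6-[4-(benzyloxy)-3,5-dimethoxyphenyl]-3,7-dioxabicyclo[3.3.0]octan-2-one
Product: 15 (1R,5R,6R)-6-(4-hydroxy-3,5-dimethoxyphenyl)-3,7-dioxabicyclo[3.3.0]octan-2-one
Conditions: H2 (1 atm), Pd on carbon (10 wt%), EtOAc, rt, stopped at full conversion
Reagents that add atoms: none
Why: Hydrogenolysis of the aryl benzyl ether, which is faster than cleavage of the cyclic benzylic C6–O7 bond; the reaction is stopped early because the freed para-hydroxyl makes that bond more labile.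

Step 9
Reactants: 16 vanillin
Product: 17 3-methoxy-4-[(triisopropylsilyl)oxy]benzaldehyde
Conditions: iPr3SiCl, imidazole, DMF, rt
Reagents that add atoms: chlorotriisopropylsilane, CC(C)[Si](Cl)(C(C)C)C(C)C
Why: Silylation of the phenol with a group that should survive the borohydride, hydrogenation and Mitsunobu steps and leave with fluoride at the end.

Step 10
Reactants: 18 (S)-4-benzyl-1,3-oxazolidin-2-one; 19 (benzyloxy)acetyl chloride
Product: 21 (S)-4-benzyl-3-[(benzyloxy)acetyl]-1,3-oxazolidin-2-one, via lithium oxazolidinide 20 (not isolated)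
Conditions: n-BuLi, THF, −78 °C; then 19, −78 to 0 °C
Reagents that add atoms: none
Why: N-Acylation of the lithiated oxazolidinone with the acid chloride.

Step 11
Reactants: 21 (S)-4-benzyl-3-[(benzyloxy)acetyl]-1,3-oxazolidin-2-one; 17 3-methoxy-4-[(triisopropylsilyl)oxy]benzaldehyde
Product: 24 (4S)-4-benzyl-3-{(2S,3R)-2-(benzyloxy)-3-hydroxy-3-[3-methoxy-4-(triisopropylsilyloxy)phenyl]propanoyl}-1,3-oxazolidin-2-one, via boron enolate 22 (not isolated), via boron aldolate 23 (not isolated)
Conditions: Bu2BOTf, Et3N, CH2Cl2, −78 to 0 °C; 17, −78 to 0 °C; then pH 7 buffer, MeOH, H2O2, 0 °C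
Reagents that add atoms: none
Why: Evans syn-aldol reaction in which the (Z)-boron enolate 22 reacts through a closed chair on the face away from the auxiliary benzyl group, setting (2S,3R), that is Cα R and the threo relation to the Cβ oxygen needed for later inversion.

Step 12
Reactants: 24 (4S)-4-benzyl-3-{(2S,3R)-2-(benzyloxy)-3-hydroxy-3-[3-methoxy-4-(triisopropylsilyloxy)phenyl]propanoyl}-1,3-oxazolidin-2-one
Product: 25 (1R,2R)-2-(benzyloxy)-1-[3-methoxy-4-(triisopropylsilyloxy)phenyl]propane-1,3-diol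
Conditions: LiBH4, MeOH (1 equiv), THF, 0 °C
Reagents that add atoms: none
Why: Reductive removal of the auxiliary by LiBH4 turns the imide carbonyl into the Cγ CH2OH without touching either stereocentre.

Step 13
Reactants: 25 (1R,2R)-2-(benzyloxy)-1-[3-methoxy-4-(triisopropylsilyloxy)phenyl]propane-1,3-diol
Product: 26 (4R,5R)-5-(benzyloxy)-2,2-di-tert-butyl-4-[3-methoxy-4-(triisopropylsilyloxy)phenyl]-1,3,2-dioxasilinane
Conditions: tBu2Si(OTf)2, 2,6-lutidine, CH2Cl2, 0 °C
Reagents that add atoms: di-tert-butylsilyl bis(trifluoromethanesulfonate), CC(C)(C)[Si](OS(=O)(=O)C(F)(F)F)(OS(=O)(=O)C(F)(F)F)C(C)(C)C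
Why: Only the 1,3-diol is free, so the bis(triflate) can only form the six-membered silylene, which ties Cα–O and Cγ–O together and is fluoride-labile.

Step 14
Reactants: 26 (4R,5R)-5-(benzyloxy)-2,2-di-tert-butyl-4-[3-methoxy-4-(triisopropylsilyloxy)phenyl]-1,3,2-dioxasilinane
Product: 27 (4R,5R)-2,2-di-tert-butyl-4-[3-methoxy-4-(triisopropylsilyloxy)phenyl]-1,3,2-dioxasilinan-5-ol
Conditions: H2 (1 atm), Pd(OH)2 on carbon, EtOAc, rt
Reagents that add atoms: none
Why: Hydrogenolysis of the alkyl benzyl ether frees the Cβ hydroxyl alone; the silylene, the aryl silyl ether and the benzylic C–O(Si) bond should be inert in a neutral aprotic solvent.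

Step 15
Reactants: 15 (1R,5R,6R)-6-(4-hydroxy-3,5-dimethoxyphenyl)-3,7-dioxabicyclo[3.3.0]octan-2-one; 27 (4R,5R)-2,2-di-tert-butyl-4-[3-methoxy-4-(triisopropylsilyloxy)phenyl]-1,3,2-dioxasilinan-5-ol
Product: 28 (1R,5R,6R)-6-[4-({(4R,5S)-2,2-di-tert-butyl-4-[3-methoxy-4-(triisopropylsilyloxy)phenyl]-1,3,2-dioxasilinan-5-yl}oxy)-3,5-dimethoxyphenyl]-3,7-dioxabicyclo[3.3.0]octan-2-one
Conditions: PPh3, diisopropyl azodicarboxylate, toluene, 0 to 40 °C
Reagents that add atoms: none
Why: Mitsunobu etherification in which the axial Cβ hydroxyl of the cis (threo) chair is activated as the oxyphosphonium ion and displaced by the phenoxide of 15 from the equatorial side with inversion, giving the trans-diequatorial (4R,5S) ether, the erythro (αR,βS) pattern; no aryl group is antiperiplanar to the leaving group in the ring, so aryl participation is shut off.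

Step 16
Reactants: 28 (1R,5R,6R)-6-[4-({(4R,5S)-2,2-di-tert-butyl-4-[3-methoxy-4-(triisopropylsilyloxy)phenyl]-1,3,2-dioxasilinan-5-yl}oxy)-3,5-dimethoxyphenyl]-3,7-dioxabicyclo[3.3.0]octan-2-one
Product: 29 (1R,5R,6R)-6-(4-{[(1R,2S)-1,3-dihydroxy-1-(4-hydroxy-3-methoxyphenyl)propan-2-yl]oxy}-3,5-dimethoxyphenyl)-3,7-dioxabicyclo[3.3.0]octan-2-one (target)
Conditions: Bu4NF, AcOH (1:1, excess), THF, 0 °C to rt
Reagents that add atoms: none
Why: Buffered fluoride cleaves both Si–O bonds of the silylene and the aryl silyl ether without a base strong enough to reopen ring B or disturb the lactone.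

**Compound list**

1 | (tert-butyldimethylsilyloxy)acetaldehyde | O=CCO[Si](C)(C)C(C)(C)C | starting material
2 | methyl acrylate | C=CC(=O)OC | starting material
3 | methyl 4-[(tert-butyldimethylsilyl)oxy]-3-hydroxy-2-methylidenebutanoate (racemic) | C=C(C(=O)OC)C(O)CO[Si](C)(C)C(C)(C)C | intermediate
4 | methyl 3-acetoxy-4-[(tert-butyldimethylsilyl)oxy]-2-methylidenebutanoate (racemic) | C=C(C(=O)OC)C(OC(C)=O)CO[Si](C)(C)C(C)(C)C | intermediate
5 | bis(pinacolato)diboron | CC1(C)OB(OC1(C)C)B1OC(C)(C)C(C)(C)O1 | starting material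
6 | methyl (E)-4-[(tert-butyldimethylsilyl)oxy]-2-[(4,4,5,5-tetramethyl-1,3,2-dioxaborolan-2-yl)methyl]but-2-enoate | COC(=O)/C(=C/CO[Si](C)(C)C(C)(C)C)CB1OC(C)(C)C(C)(C)O1 | intermediate
7 | syringaldehyde | COc1cc(C=O)cc(OC)c1O | starting material
8 | 4-(benzyloxy)-3,5-dimethoxybenzaldehyde | COc1cc(C=O)cc(OC)c1OCc1ccccc1 | intermediate
9 | methyl (3R,4R)-4-[4-(benzyloxy)-3,5-dimethoxyphenyl]-3-{[(tert-butyldimethylsilyl)oxy]methyl}-2-methylidene-4-[(pinacolboryl)oxy]butanoate (syn borate) | COC(=O)C(=C)[C@H](CO[Si](C)(C)C(C)(C)C)[C@@H](OB1OC(C)(C)C(C)(C)O1)c1cc(OC)c(OCc2ccccc2)c(OC)c1 | intermediate (not isolated)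
10 | (4R,5R)-5-[4-(benzyloxy)-3,5-dimethoxyphenyl]-4-{[(tert-butyldimethylsilyl)oxy]methyl}-3-methylideneoxolan-2-one | C=C1C(=O)O[C@@H](c2cc(OC)c(OCc3ccccc3)c(OC)c2)[C@H]1CO[Si](C)(C)C(C)(C)C | intermediate
11 | (4R,5R)-5-[4-(benzyloxy)-3,5-dimethoxyphenyl]-4-(hydroxymethyl)-3-methylideneoxolan-2-one | C=C1C(=O)O[C@@H](c2cc(OC)c(OCc3ccccc3)c(OC)c2)[C@H]1CO | intermediate
12 | (4R)-4-{(R)-[4-(benzyloxy)-3,5-dimethoxyphenyl](hydroxy)methyl}-3-methylideneoxolan-2-one | C=C1C(=O)OC[C@@H]1[C@@H](O)c1cc(OC)c(OCc2ccccc2)c(OC)c1 | intermediate (not isolated)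
13 | (4R)-4-{(R)-[4-(benzyloxy)-3,5-dimethoxyphenyl](hydroxy)methyl}-3-(iodomethyl)oxolan-2-one (both C3 epimers) | ICC1C(=O)OC[C@@H]1[C@@H](O)c1cc(OC)c(OCc2ccccc2)c(OC)c1 | intermediate (not isolated)
14 | (1R,5R,6R)-6-[4-(benzyloxy)-3,5-dimethoxyphenyl]-3,7-dioxabicyclo[3.3.0]octan-2-one | COc1cc([C@@H]2OC[C@@H]3C(=O)OC[C@@H]32)cc(OC)c1OCc1ccccc1 | intermediate
15 | (1R,5R,6R)-6-(4-hydroxy-3,5-dimethoxyphenyl)-3,7-dioxabicyclo[3.3.0]octan-2-one | COc1cc([C@@H]2OC[C@@H]3C(=O)OC[C@@H]32)cc(OC)c1O | intermediate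
16 | vanillin | COc1cc(C=O)ccc1O | starting material
17 | 3-methoxy-4-[(triisopropylsilyl)oxy]benzaldehyde | COc1cc(C=O)ccc1O[Si](C(C)C)(C(C)C)C(C)C | intermediate
18 | (S)-4-benzyl-1,3-oxazolidin-2-one | O=C1N[C@@H](Cc2ccccc2)CO1 | starting material
19 | (benzyloxy)acetyl chloride | O=C(Cl)COCc1ccccc1 | starting material
20 | lithium (S)-4-benzyl-2-oxo-1,3-oxazolidin-3-ide | [Li+].O=C1[N-][C@@H](Cc2ccccc2)CO1 | intermediate (not isolated)
21 | (S)-4-benzyl-3-[(benzyloxy)acetyl]-1,3-oxazolidin-2-one | O=C(COCc1ccccc1)N1C(=O)OC[C@@H]1Cc1ccccc1 | intermediate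
22 | (Z)-dibutylboron enolate of 21 | CCCCB(CCCC)O/C(=C\OCc1ccccc1)N1C(=O)OC[C@@H]1Cc1ccccc1 | intermediate (not isolated)
23 | dibutylboron aldolate of 24 | COc1cc([C@@H](OB(CCCC)CCCC)[C@@H](C(=O)N2C(=O)OC[C@@H]2Cc2ccccc2)OCc2ccccc2)ccc1O[Si](C(C)C)(C(C)C)C(C)C | intermediate (not isolated)
24 | (4S)-4-benzyl-3-{(2S,3R)-2-(benzyloxy)-3-hydroxy-3-[3-methoxy-4-(triisopropylsilyloxy)phenyl]propanoyl}-1,3-oxazolidin-2-one | COc1cc([C@@H](O)[C@@H](C(=O)N2C(=O)OC[C@@H]2Cc2ccccc2)OCc2ccccc2)ccc1O[Si](C(C)C)(C(C)C)C(C)C | intermediate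
25 | (1R,2R)-2-(benzyloxy)-1-[3-methoxy-4-(triisopropylsilyloxy)phenyl]propane-1,3-diol | COc1cc([C@@H](O)[C@@H](CO)OCc2ccccc2)ccc1O[Si](C(C)C)(C(C)C)C(C)C | intermediate
26 | (4R,5R)-5-(benzyloxy)-2,2-di-tert-butyl-4-[3-methoxy-4-(triisopropylsilyloxy)phenyl]-1,3,2-dioxasilinane | COc1cc([C@H]2O[Si](C(C)(C)C)(C(C)(C)C)OC[C@H]2OCc2ccccc2)ccc1O[Si](C(C)C)(C(C)C)C(C)C | intermediate
27 | (4R,5R)-2,2-di-tert-butyl-4-[3-methoxy-4-(triisopropylsilyloxy)phenyl]-1,3,2-dioxasilinan-5-ol | COc1cc([C@H]2O[Si](C(C)(C)C)(C(C)(C)C)OC[C@H]2O)ccc1O[Si](C(C)C)(C(C)C)C(C)C | intermediate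
28 | (1R,5R,6R)-6-[4-({(4R,5S)-2,2-di-tert-butyl-4-[3-methoxy-4-(triisopropylsilyloxy)phenyl]-1,3,2-dioxasilinan-5-yl}oxy)-3,5-dimethoxyphenyl]-3,7-dioxabicyclo[3.3.0]octan-2-one | COc1cc([C@H]2O[Si](C(C)(C)C)(C(C)(C)C)OC[C@@H]2Oc2c(OC)cc([C@@H]3OC[C@@H]4C(=O)OC[C@@H]43)cc2OC)ccc1O[Si](C(C)C)(C(C)C)C(C)C | intermediate
29 | (1R,5R,6R)-6-(4-{[(1R,2S)-1,3-dihydroxy-1-(4-hydroxy-3-methoxyphenyl)propan-2-yl]oxy}-3,5-dimethoxyphenyl)-3,7-dioxabicyclo[3.3.0]octan-2-one | COc1cc([C@@H](O)[C@H](CO)Oc2c(OC)cc([C@@H]3OC[C@@H]4C(=O)OC[C@@H]43)cc2OC)ccc1O | target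

**Step count**

Total: 16 steps. Longest linear sequence: 9 steps (1, 2, 3, 5, 6, 7, 8, 15, 16).

**Steps most likely to fail**

1. Step 7 (carries the label). The primary C4 alkoxide may close onto C8 before acyl transfer and give the regioisomeric bicycle with the aryl group on the lactone ring. The endo-type closure may also be too slow, leaving room for oligomerisation or migration of the double bond into the ring. Fallback with known reactions, from 10 back to 14, in which the roles of the two exocyclic carbons are swapped by oxidation level instead of acyl transfer. Lactone 10 is reduced with iBu2AlH (CH2Cl2, −78 °C) to (1R,2R)-1-aryl-2-(silyloxymethyl)-3-methylidenebutane-1,4-diol F1. The primary allylic hydroxyl is sulfonylated selectively (TsCl, Et3N, CH2Cl2, 0 °C) to the monotosylate F2. NaH in THF closes the (2R,3R)-4-methylideneoxolane F3 by 5-exo-tet displacement, with C6 untouched; the former carbonyl carbon is now C8. Hydroboration–oxidation (9-borabicyclo[3.3.1]nonane, then NaBO3) from the face opposite to the two cis substituents should give the all-cis oxolanylmethanol F4. TEMPO with PhI(OAc)2 in MeCN–H2O oxidises it to the oxolane-3-carboxylic acid F5. Bu4NF then removes the silyl group, and the cis hydroxy acid F6 lactonises on mild acidification or with a carbodiimide to 14.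

2. Step 5. The electron-poor boronate may be too little accelerated by the phosphoric acid, so that a slow background reaction erodes the enantioselectivity. Prolonged acid and heat could also ionise C6 and drain the cis lactone to the trans isomer. Fallback from 8 and 6 back to 10: the two are heated in toluene (80 °C) without acid, the known thermal allylboration–lactonisation of this boronate class. It runs through the same chair and should give the cis lactone as the racemate, that is 9 and 10 together with the enantiomeric borate F7 and the enantiomeric lactone F8. The enantiomers are separated by preparative chromatography on a chiral stationary phase, and 10 re-enters at step 6.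

3. Step 15. The di-ortho-substituted phenoxide is a slow nucleophile, so the activated axial alcohol may undergo E2 elimination or be captured by the hydrazide instead. Fallback from 7 and 27 back to 28: the ether is made before the key step on syringaldehyde 7, whose formyl group makes the phenol far more acidic. Mitsunobu reaction of 7 with 27 (PPh3, diisopropyl azodicarboxylate, toluene) gives, with inversion at Cβ, the side-chain aldehyde F9. F9 is taken through the conditions of step 5 with 6, giving the side-chain borate F10 and then the side-chain lactone F11. The primary silyl ether alone is cleaved with pyridinium p-toluenesulfonate in MeOH to the side-chain hydroxy lactone F12; the silylene and the aryl silyl ether should survive. The conditions of step 7 then lead through the side-chain translactonised lactone F13 and the side-chain iodomethyl lactone F14 to 28.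

**Further compounds**

F1 | step 7 | (1R,2R)-1-[4-(benzyloxy)-3,5-dimethoxyphenyl]-2-{[(tert-butyldimethylsilyl)oxy]methyl}-3-methylidenebutane-1,4-diol | C=C(CO)[C@H](CO[Si](C)(C)C(C)(C)C)[C@@H](O)c1cc(OC)c(OCc2ccccc2)c(OC)c1
F2 | step 7 | (3R,4R)-4-[4-(benzyloxy)-3,5-dimethoxyphenyl]-3-{[(tert-butyldimethylsilyl)oxy]methyl}-4-hydroxy-2-methylidenebutyl 4-methylbenzenesulfonate | C=C(COS(=O)(=O)c1ccc(C)cc1)[C@H](CO[Si](C)(C)C(C)(C)C)[C@@H](O)c1cc(OC)c(OCc2ccccc2)c(OC)c1
F3 | step 7 | (2R,3R)-2-[4-(benzyloxy)-3,5-dimethoxyphenyl]-3-{[(tert-butyldimethylsilyl)oxy]methyl}-4-methylideneoxolane | C=C1CO[C@@H](c2cc(OC)c(OCc3ccccc3)c(OC)c2)[C@H]1CO[Si](C)(C)C(C)(C)C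
F4 | step 7 | [(3S,4R,5R)-5-[4-(benzyloxy)-3,5-dimethoxyphenyl]-4-{[(tert-butyldimethylsilyl)oxy]methyl}oxolan-3-yl]methanol | COc1cc([C@@H]2OC[C@H](CO)[C@@H]2CO[Si](C)(C)C(C)(C)C)cc(OC)c1OCc1ccccc1
F5 | step 7 | (3R,4R,5R)-5-[4-(benzyloxy)-3,5-dimethoxyphenyl]-4-{[(tert-butyldimethylsilyl)oxy]methyl}oxolane-3-carboxylic acid | COc1cc([C@@H]2OC[C@H](C(=O)O)[C@@H]2CO[Si](C)(C)C(C)(C)C)cc(OC)c1OCc1ccccc1
F6 | step 7 | (3R,4R,5R)-5-[4-(benzyloxy)-3,5-dimethoxyphenyl]-4-(hydroxymethyl)oxolane-3-carboxylic acid | COc1cc([C@@H]2OC[C@H](C(=O)O)[C@@H]2CO)cc(OC)c1OCc1ccccc1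
F7 | step 5 | methyl (3S,4S)-4-[4-(benzyloxy)-3,5-dimethoxyphenyl]-3-{[(tert-butyldimethylsilyl)oxy]methyl}-2-methylidene-4-[(pinacolboryl)oxy]butanoate (enantiomer of 9) | COC(=O)C(=C)[C@@H](CO[Si](C)(C)C(C)(C)C)[C@H](OB1OC(C)(C)C(C)(C)O1)c1cc(OC)c(OCc2ccccc2)c(OC)c1
F8 | step 5 | (4S,5S)-5-[4-(benzyloxy)-3,5-dimethoxyphenyl]-4-{[(tert-butyldimethylsilyl)oxy]methyl}-3-methylideneoxolan-2-one (enantiomer of 10) | C=C1C(=O)O[C@H](c2cc(OC)c(OCc3ccccc3)c(OC)c2)[C@@H]1CO[Si](C)(C)C(C)(C)C
F9 | step 15 | 4-({(4R,5S)-2,2-di-tert-butyl-4-[3-methoxy-4-(triisopropylsilyloxy)phenyl]-1,3,2-dioxasilinan-5-yl}oxy)-3,5-dimethoxybenzaldehyde | COc1cc([C@H]2O[Si](C(C)(C)C)(C(C)(C)C)OC[C@@H]2Oc2c(OC)cc(C=O)cc2OC)ccc1O[Si](C(C)C)(C(C)C)C(C)C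
F10 | step 15 | syn borate corresponding to 9 with the silylene-protected side chain of 28 in place of benzyl | COc1cc([C@H]2O[Si](C(C)(C)C)(C(C)(C)C)OC[C@@H]2Oc2c(OC)cc([C@H](OB3OC(C)(C)C(C)(C)O3)[C@@H](CO[Si](C)(C)C(C)(C)C)C(=C)C(=O)OC)cc2OC)ccc1O[Si](C(C)C)(C(C)C)C(C)C
F11 | step 15 | cis lactone corresponding to 10 with the side chain of 28 in place of benzyl | COc1cc([C@H]2O[Si](C(C)(C)C)(C(C)(C)C)OC[C@@H]2Oc2c(OC)cc([C@@H]3OC(=O)C(=C)[C@@H]3CO[Si](C)(C)C(C)(C)C)cc2OC)ccc1O[Si](C(C)C)(C(C)C)C(C)C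
F12 | step 15 | hydroxy lactone corresponding to 11 with the side chain of 28 in place of benzyl | COc1cc([C@H]2O[Si](C(C)(C)C)(C(C)(C)C)OC[C@@H]2Oc2c(OC)cc([C@@H]3OC(=O)C(=C)[C@@H]3CO)cc2OC)ccc1O[Si](C(C)C)(C(C)C)C(C)C
F13 | step 15 | translactonised lactone corresponding to 12 with the side chain of 28 in place of benzyl | COc1cc([C@H]2O[Si](C(C)(C)C)(C(C)(C)C)OC[C@@H]2Oc2c(OC)cc([C@H](O)[C@H]3COC(=O)C3=C)cc2OC)ccc1O[Si](C(C)C)(C(C)C)C(C)C
F14 | step 15 | iodomethyl lactone corresponding to 13 with the side chain of 28 in place of benzyl (both epimers at the iodomethyl-bearing carbon) | COc1cc([C@H]2O[Si](C(C)(C)C)(C(C)(C)C)OC[C@@H]2Oc2c(OC)cc([C@H](O)[C@H]3COC(=O)C3CI)cc2OC)ccc1O[Si](C(C)C)(C(C)C)C(C)C
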